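**Strategy**

- Retrosynthesis: ring A (the phenol ring) is taken apart completely by cutting its C(OAr)–CH, C(alkyl)–C(OH) and C(OH)–CH bonds. This leaves an aryloxy(isopropenyl)carbene of chromium, one CO ligand and a chiral terminal alkyne.
- The carbene C–O bond is then cut to (S)-curcuphenol, whose side chain is cut at CH2–CH= (B-alkyl Suzuki coupling) and at the benzylic C–CH3 bond (SN2′ methylation).
- Enabling feature: ring A is a 1,4-dioxygenated benzene. Its free OH is para to the carbon carrying the diaryl ether oxygen, the 6-methylhept-5-en-2-yl chain is ortho to OH, the methyl is ortho to OAr, and the two other ring atoms are CH. This is the 4-alkoxyphenol pattern that a carbene/CO/alkyne benzannulation delivers.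
- Forward: ring B is bought as an arene and carried to (S)-curcuphenol (steps 1 to 5), and its oxygen is attached to a chromium carbene carbon (steps 6 and 7). Ring A is built last around that oxygen from the carbene, CO and an alkyne made from (S)-citronellal (steps 8 and 9), which completes the diaryl ether without any aryl C–O coupling.
- Stereochemistry: the ring-B centre is set by the chiral ligand in the copper-catalysed SN2′ methylation (step 3). The ring-A centre is C3 of (S)-citronellal. Neither is touched afterwards.

Key step: step 9

Assumption: the Taniaphos enantiomer for step 3 is chosen from the sense of induction known for cinnamyl bromide itself (aryl, vinyl, methyl and H rank identically in 4 and in 3-phenylbut-1-ene); both ligand enantiomers are commercial, so the (S) product is accessible either way.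

**Route**

Step 1
Reactants: 1 2-methoxy-4-methylbenzaldehyde
Product: 2 rac-1-(2-methoxy-4-methylphenyl)prop-2-en-1-ol
Conditions: CH2=CHMgBr (1.2 equiv), THF, 0 °C; then H2O
Reagents that add atoms: vinylmagnesium bromide, C=C[Mg]Br
Why: Grignard 1,2-addition to an aryl aldehyde is reliable, and the carbinol centre, formed racemic, is erased in step 2.

Step 2
Reactants: 2 rac-1-(2-methoxy-4-methylphenyl)prop-2-en-1-ol
Product: 3 (E)-1-(3-bromoprop-1-en-1-yl)-2-methoxy-4-methylbenzene
Conditions: PBr3 (0.4 equiv), Et2O, 0 °C; used at once without storage
Reagents that add atoms: phosphorus tribromide, BrP(Br)Br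
Why: bromination of a 1-arylallyl alcohol with PBr3 proceeds with allylic transposition (SN2′ attack or ion-pair collapse, with equilibration of any secondary bromide) to the conjugated primary bromide, and conjugation with the electron-rich ring makes the (E)-cinnamyl isomer the thermodynamic product.

Step 3
Reactants: 3 (E)-1-(3-bromoprop-1-en-1-yl)-2-methoxy-4-methylbenzene
Product: 4 (S)-1-(but-3-en-2-yl)-2-methoxy-4-methylbenzene
Conditions: MeMgBr (1.2 equiv), CuBr·SMe2 (3 mol%), Taniaphos [1-(α-dimethylamino-2-diphenylphosphinobenzyl)-2-diphenylphosphinoferrocene, single enantiomer giving the (S) product, 3.5 mol%], CH2Cl2, −78 °C, slow addition of 3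
Reagents that add atoms: methylmagnesium bromide, C[Mg]Br
Why: copper-catalysed asymmetric allylic alkylation (SN2′) of cinnamyl-type bromides with MeMgBr under a monovalent copper–ferrocenyl diphosphine catalyst is known to favour the branched alkene, and the chiral ligand decides which enantiotopic face of the alkene receives the methyl group, which sets the (S) benzylic centre.

Step 4
Reactants: 4 (S)-1-(but-3-en-2-yl)-2-methoxy-4-methylbenzene; 5 1-bromo-2-methylprop-1-ene
Product: 7 (S)-curcuphenol methyl ether [2-methoxy-4-methyl-1-((2S)-6-methylhept-5-en-2-yl)benzene], via B-alkyl-9-BBN borane 6 (not isolated)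
Conditions: 9-BBN-H (1.1 equiv), THF, 0 °C to rt; then 5 (1.5 equiv), PdCl2(dppf) (3 mol%), 3 M aq NaOH, THF, 65 °C
Reagents that add atoms: none
Why: 9-BBN adds anti-Markovnikov to the monosubstituted vinyl group without touching the benzylic stereocentre, and the primary B-alkyl borane then undergoes B-alkyl Suzuki–Miyaura coupling with the alkenyl bromide under PdCl2(dppf) and aqueous hydroxide, where β-hydride elimination is slow.

Step 5
Reactants: 7 (S)-curcuphenol methyl ether
Product: 8 (S)-curcuphenol [5-methyl-2-((2S)-6-methylhept-5-en-2-yl)phenol]
Conditions: NaSEt (4 equiv), DMF, 130 °C; then aq HCl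
Reagents that add atoms: none
Why: SN2 attack of ethanethiolate on the O-methyl group in hot DMF (thiolate O-demethylation of an aryl methyl ether) releases the phenoxide while the trisubstituted alkene and the benzylic stereocentre are inert to these conditions.

Step 6
Reactants: 9 2-bromopropene; 10 chromium hexacarbonyl Cr(CO)6
Product: 13 tetramethylammonium pentacarbonyl(2-methylprop-2-enoyl)chromate, via isopropenyllithium 11 (not isolated), via lithium acyl chromate 12 (not isolated)
Conditions: t-BuLi (2.0 equiv), Et2O, −78 °C; 10 (1.0 equiv), −78 °C to rt; then Me4NBr, H2O, 0 °C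
Reagents that add atoms: tetramethylammonium bromide, C[N+](C)(C)C.[Br-]
Why: bromine–lithium exchange gives isopropenyllithium, which adds to a carbonyl ligand of zerovalent Cr(CO)6 to form the acyl chromate, and cation metathesis with Me4NBr precipitates the storable tetramethylammonium salt, the standard entry to heteroatom-stabilised chromium carbene complexes.

Step 7
Reactants: 8 (S)-curcuphenol; 13 tetramethylammonium pentacarbonyl(2-methylprop-2-enoyl)chromate
Product: 15 pentacarbonyl{[5-methyl-2-((2S)-6-methylhept-5-en-2-yl)phenoxy](prop-1-en-2-yl)methylidene}chromium, via acetoxycarbene complex 14 (not isolated)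
Conditions: 13 (1.3 equiv), AcBr (1.3 equiv), CH2Cl2, −40 °C; then 8 (1.0 equiv), −40 to 0 °C, Ar, dark; cold filtration through silica (hexane)
Reagents that add atoms: none
Why: O-acylation of the acyl chromate gives a strongly electrophilic acetoxycarbene complex, and addition–elimination of the phenol at the carbene carbon with loss of acetic acid (acyloxy-to-aryloxy exchange, the known route to aryloxycarbene complexes) forms the aryl–O–C bond at low temperature without affecting the stereocentre.

Step 8
Reactants: 16 (S)-citronellal [(3S)-3,7-dimethyloct-6-enal]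
Product: 18 (S)-3,7-dimethyloct-6-en-1-yne, via alkenyl nonaflate 17 (not isolated)
Conditions: C4F9SO2F (1.2 equiv), phosphazene base P2-Et (2.3 equiv), DMF, −30 °C to rt
Reagents that add atoms: none
Why: O-sulfonylation of the aldehyde enolate with nonafluorobutanesulfonyl fluoride followed by base-induced β-elimination of the alkenyl nonaflate (the one-pot aldehyde-to-terminal-alkyne conversion with phosphazene bases) keeps all ten carbons, and the C3 centre is retained because it is not an acidic position in the aldehyde or the nonaflate and is only weakly acidic in the alkyne.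

Step 9
Reactants: 18 (S)-3,7-dimethyloct-6-en-1-yne; 15 pentacarbonyl{[5-methyl-2-((2S)-6-methylhept-5-en-2-yl)phenoxy](prop-1-en-2-yl)methylidene}chromium
Product: 20 5-methyl-2-[(2S)-6-methylhept-5-en-2-yl]-4-{5-methyl-2-[(2S)-6-methylhept-5-en-2-yl]phenoxy}phenol, via tricarbonylchromium arene complex 19 (not isolated)
Conditions: 18 (1.5 equiv), THF (0.05 M), 50 °C, Ar; then air, daylight, Et2O, rt
Reagents that add atoms: none
Why: Thermal loss of one CO from 15 lets alkyne 18 coordinate and insert into the Cr=C bond to give a vinylcarbene, CO insertion converts this into a chromium-bound dienylketene, and electrocyclisation followed by tautomerisation of the cyclohexadienone gives the phenol as its Cr(CO)3 complex 19, which air and light cleave to 20. The closest known reaction type is the Dötz benzannulation of alkenyl(alkoxy)- and alkenyl(aryloxy)carbene complexes of chromium with terminal alkynes, which gives 4-alkoxy- or 4-aryloxyphenols. Ring A, the only ring formed, closes by 6π-electrocyclisation of the dienylketene, which joins the CO-derived carbon to the isopropenyl CH2, after the two insertions have joined the carbene carbon to the alkyne CH and the substituted alkyne carbon to CO. No stereocentre is created and no bond at either existing (S) centre is broken, so both are carried through unchanged. The step needs regioselective alkyne insertion, secured by the size difference between H and the α-branched alkyl group of 18, which places the chain next to the CO-derived C–OH and the CH next to the aryloxy carbon. It also needs benzannulation to outrun capture of the vinylcarbene by the tethered alkene, which the trisubstituted nature of that alkene, the alkenyl carbene and the coordinating solvent all favour, while the non-oxidative release from chromium spares the oxidisable 4-aryloxyphenol.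

**Compound list**

1 | 2-methoxy-4-methylbenzaldehyde | COc1cc(C)ccc1C=O | starting material
2 | rac-1-(2-methoxy-4-methylphenyl)prop-2-en-1-ol | C=CC(O)c1ccc(C)cc1OC | intermediate
3 | (E)-1-(3-bromoprop-1-en-1-yl)-2-methoxy-4-methylbenzene | COc1cc(C)ccc1/C=C/CBr | intermediate
4 | (S)-1-(but-3-en-2-yl)-2-methoxy-4-methylbenzene | C=C[C@H](C)c1ccc(C)cc1OC | intermediate
5 | 1-bromo-2-methylprop-1-ene | CC(C)=CBr | starting material
6 | 9-[(3S)-3-(2-methoxy-4-methylphenyl)butyl]-9-borabicyclo[3.3.1]nonane | COc1cc(C)ccc1[C@@H](C)CCB1C2CCCC1CCC2 | intermediate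
7 | (S)-curcuphenol methyl ether, 2-methoxy-4-methyl-1-[(2S)-6-methylhept-5-en-2-yl]benzene | CC(C)=CCC[C@H](C)c1ccc(C)cc1OC | intermediate
8 | (S)-curcuphenol, 5-methyl-2-[(2S)-6-methylhept-5-en-2-yl]phenol | CC(C)=CCC[C@H](C)c1ccc(C)cc1O | intermediate
9 | 2-bromopropene | CC(Br)=C | starting material
10 | chromium hexacarbonyl Cr(CO)6 | [C-]#[O+].[C-]#[O+].[C-]#[O+].[C-]#[O+].[C-]#[O+].[C-]#[O+].[Cr] | starting material
11 | isopropenyllithium (prop-1-en-2-yllithium) | [Li]C(C)=C | intermediate
12 | lithium pentacarbonyl(2-methylprop-2-enoyl)chromate | [Li+].C=C(C)C([O-])=[Cr](=C=O)(=C=O)(=C=O)(=C=O)=C=O | intermediate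
13 | tetramethylammonium pentacarbonyl(2-methylprop-2-enoyl)chromate | C[N+](C)(C)C.C=C(C)C([O-])=[Cr](=C=O)(=C=O)(=C=O)(=C=O)=C=O | intermediate
14 | pentacarbonyl[acetoxy(prop-1-en-2-yl)methylidene]chromium | CC(=O)OC(C(C)=C)=[Cr](=C=O)(=C=O)(=C=O)(=C=O)=C=O | intermediate
15 | pentacarbonyl{[5-methyl-2-((2S)-6-methylhept-5-en-2-yl)phenoxy](prop-1-en-2-yl)methylidene}chromium | CC(C)=CCC[C@H](C)c1ccc(C)cc1OC(C(C)=C)=[Cr](=C=O)(=C=O)(=C=O)(=C=O)=C=O | intermediate
16 | (S)-citronellal, (3S)-3,7-dimethyloct-6-enal | CC(C)=CCC[C@H](C)CC=O | starting material
17 | (3S)-3,7-dimethylocta-1,6-dien-1-yl nonafluorobutane-1-sulfonate (E/Z mixture) | CC(C)=CCC[C@H](C)C=COS(=O)(=O)C(F)(F)C(F)(F)C(F)(F)C(F)(F)F | intermediate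
18 | (S)-3,7-dimethyloct-6-en-1-yne | CC(C)=CCC[C@H](C)C#C | intermediate
19 | tricarbonyl(η6-arene)chromium complex of 20, Cr(CO)3 on ring A (metal fragment written as separate components) | CC(C)=CCC[C@H](C)c1cc(Oc2cc(C)ccc2[C@@H](C)CCC=C(C)C)c(C)cc1O.[C-]#[O+].[C-]#[O+].[C-]#[O+].[Cr] | intermediate
20 | 5-methyl-2-[(2S)-6-methylhept-5-en-2-yl]-4-{5-methyl-2-[(2S)-6-methylhept-5-en-2-yl]phenoxy}phenol | CC(C)=CCC[C@H](C)c1cc(Oc2cc(C)ccc2[C@@H](C)CCC=C(C)C)c(C)cc1O | target

**Summary**

Total step count: 9 steps.
Longest linear sequence: 7 steps (steps 1, 2, 3, 4, 5, 7 and 9, from 1 to 20).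

**Steps most likely to fail**

Step 9. The chromium vinylcarbene or dienylketene may be diverted before ring closure: by cyclopropanation or metathesis-type capture by the tethered trisubstituted alkene, by cyclobutenone or furan formation, or by incomplete regiocontrol of alkyne insertion. The electron-rich product may also be oxidised during chromium removal. The fallback makes the diaryl ether by C–O coupling and needs none of steps 6 to 8; it sets out from 4 and 8 and returns to the route at 20.
- Ring bromination of 4 (NBS, MeCN, 0 °C, dark) should occur para to the methoxy group and give (S)-1-bromo-5-(but-3-en-2-yl)-4-methoxy-2-methylbenzene F1.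
- Ullmann coupling of this bromide with 8 (CuI, N,N-dimethylglycine, Cs2CO3, dioxane, 100 °C) should give 1-[(2S)-but-3-en-2-yl]-2-methoxy-4-methyl-5-{5-methyl-2-[(2S)-6-methylhept-5-en-2-yl]phenoxy}benzene F2.
- 9-BBN, which prefers the vinyl group to the trisubstituted alkene, should convert it into its B-alkyl-9-BBN adduct F3.
- Coupling in the same flask with 5 under the conditions of step 4 should give the target O-methyl ether F4.
- NaSEt in DMF as in step 5 should then deliver 20.

Step 7. Acyl transfer from the acetoxycarbene to the phenol oxygen, which would return the acyl chromate, may compete with substitution at the carbene carbon. The aryloxycarbene may also decompose thermally before it can be used. The fallback sets out from 8 and returns at 20 in one operation, without any carbene chemistry: one-electron oxidative homocoupling of 8 (laccase, O2, aqueous buffer/acetone, rt, or Ag2CO3 on Celite, benzene, rt). The phenoxyl radical of one molecule should couple through oxygen to the para carbon of a second. C–C linked biaryl dimers are to be expected beside the ether and would have to be separated by chromatography. No new compound arises on this path.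

Step 3. The ortho-methoxy group may erode branched-versus-linear regioselectivity and facial selectivity by chelating magnesium, and the labile, electron-rich bromide may undergo uncatalysed SN2 substitution. The fallback sets out from 1 and returns at 4, bypassing 2 and 3.
- Wittig methylenation of 1 (Ph3PCH3Br, KOtBu, THF, 0 °C) should give 2-methoxy-4-methyl-1-vinylbenzene F5.
- Nickel-catalysed asymmetric hydrovinylation ([(η3-C3H5)NiBr]2, chiral phosphoramidite ligand, Na[B(3,5-(CF3)2C6H3)4], ethylene 1 atm, CH2Cl2, −70 °C) should add H and vinyl across the styrene double bond with the vinyl group at the benzylic carbon. The ligand controls the face and should give 4 directly.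

**Further compounds**

F1 | step 9 | (S)-1-bromo-5-(but-3-en-2-yl)-4-methoxy-2-methylbenzene | C=C[C@H](C)c1cc(Br)c(C)cc1OC
F2 | step 9 | 1-[(2S)-but-3-en-2-yl]-2-methoxy-4-methyl-5-{5-methyl-2-[(2S)-6-methylhept-5-en-2-yl]phenoxy}benzene | C=C[C@H](C)c1cc(Oc2cc(C)ccc2[C@@H](C)CCC=C(C)C)c(C)cc1OC
F3 | step 9 | B-alkyl-9-BBN adduct of F2, 9-[(3S)-3-(2-methoxy-4-methyl-5-{5-methyl-2-[(2S)-6-methylhept-5-en-2-yl]phenoxy}phenyl)butyl]-9-borabicyclo[3.3.1]nonane | COc1cc(C)c(Oc2cc(C)ccc2[C@@H](C)CCC=C(C)C)cc1[C@@H](C)CCB1C2CCCC1CCC2
F4 | step 9 | target O-methyl ether, 2-methoxy-4-methyl-1-[(2S)-6-methylhept-5-en-2-yl]-5-{5-methyl-2-[(2S)-6-methylhept-5-en-2-yl]phenoxy}benzene | CC(C)=CCC[C@H](C)c1cc(Oc2cc(C)ccc2[C@@H](C)CCC=C(C)C)c(C)cc1OC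
F0 | step 7 | none | none
F5 | step 3 | 2-methoxy-4-methyl-1-vinylbenzene | C=Cc1ccc(C)cc1OC
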